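## Structural features

6-Prenylcatechin is a flavan-3-ol. Ring A, a phloroglucinol-type arene, is fused through C4a–C8a to the dihydropyran ring C, and the catechol ring B is attached to C2 by a single C–C bond. Ring A is fully differentiated: O1 at C8a, hydroxyls at C5 and C7, the 3-methylbut-2-enyl (prenyl) group at C6 between them, and its only hydrogen at C8. The two stereocentres, C2 (R, aryl) and C3 (S, hydroxyl), are neighbours on ring C and are trans. Three parts are fragile:

- the trisubstituted prenyl alkene flanked by two phenols, which strong acid closes to a dimethylchroman and which epoxidising, dihydroxylating, hydroborating and hydrogenating reagents attack;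
- the air-sensitive catechol and phloroglucinol rings;
- the benzylic C2–O1 ether para to a ring B oxygen, which can ionise and scramble C2.

The real difficulty is twofold. The prenyl group must end at C6 and not at C8. The trans C2/C3 pair must be set in the absolute sense without alkene oxidations, which the prenyl double bond would not survive. The key step exploits two correspondences: O1–C8a–C4a–C4 of rings A and C is the heterodiene of an ortho-quinone methide, and C2–C3 with aryl and oxygen trans is an E alkene carrying ring B on one carbon and boron, a latent hydroxyl, on the other. Because C6 lies between two oxygens, ring A can come from a mirror-symmetric 4-prenylphenol whose two ortho positions are equivalent, which removes the C6/C8 question.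

## Logic of the disconnections

**17 to 16.** The four aryl O–CH2OCH3 bonds are cut. Masking all four phenols with one acetal type keeps the arenes inert to base, organolithium, hydride and peroxide, and leaves a single final operation. The demand is an acid mild enough to leave the prenyl alkene and the C2–O1 bond alone.

**16 to 14 (through 15).** The C3–O bond is traded for a C3–B bond. Boron can ride on an alkene carbon through a cycloaddition and is later replaced by oxygen with retention. This removes any oxidation of a C=C bond from the route, so the prenyl group is never at risk. The demand is a boron oxidation faster than β-elimination of the O1 aryloxide.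

**14 to 8 and 12 (through 13).** O1–C2 and C3–C4 are cut together, which opens ring C and removes both stereocentres in one stroke. Ring A with C4 becomes 8, the source of the heterodiene 13. Ring B with C2 and C3 becomes the E double bond of 12. The gain is the largest in the plan: two fragments of similar size, no stereocentre in either. The demand is a chiral acid that forms 13 from 8, steers the aryl-bearing carbon to O1, and selects one face of the E alkene.

**8 to 7 to 6.** The C4–C4a bond is cut, with a change of oxidation level at C4. Since 6 has a mirror plane through C1 and C4 of the phenol, either ortho carbon gives the same product. The demand is an ortho-selective one-carbon homologation that stops after one carbon, and gentle handling of the ionisable benzylic alcohol 8.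

**6 to 5.** The C8a–O bond is traced back to a C–Cl bond. A chlorine keeps that position silent during the preceding organolithium step, and a free phenol there would misdirect it. The demand is a C–O coupling that works on an electron-rich aryl chloride.

**5 to 2 and 3 (through 4), then 2 to 1.** The aryl–CH2 bond of the prenyl group is cut at the carbon between the two acetal oxygens. That is the one position both acetals direct a lithium base to, so the C6 placement is decided by the symmetry of 2. The demand is deprotonation without attack on the halogen, which is why 1 carries chlorine and not bromine, and alkylation of 3 at its primary carbon.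

**12 to 10 and 11, then 10 to 9.** The aryl–vinyl bond is cut. The vinyl boronate 11 already holds the tetracoordinate boron, so E geometry can be set in one C–C coupling. The demand is a coupling in which the boron group is a spectator.

## Other disconnections considered

**Alternative 1:** The cut removes C4a–C8a and C6–C7, so ring A does not exist before the key step and ring C closes in the same operation. Base would convert the keto ynoate A1 into its C4a enolate, which adds to the oxygen-bearing alkyne carbon C8a in a Michael addition. The C6 enolate then acylates the ester carbon C7 in a Claisen condensation, and tautomerisation aromatises ring A to give A2.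

- In favour: the prenyl position is fixed by chain connectivity, since C6 is simply the second α-carbon of the ketone. Both stereocentres would be set on an acyclic ring B fragment before any prenyl alkene is present, by established asymmetric oxidation chemistry. On that point the alternative is better than the chosen plan, whose enantiocontrol rests on an untested catalyst–substrate match.
- Against: A1 is a 3-alkoxypropiolate of a secondary, electron-rich benzylic alcohol, a group with few reliable preparations and a C–O bond prone to ionise. The ketone has two enolisable sides, and only C4a-first leads on. The Michael adduct needs the alkene geometry that lets C6 reach C7. A2 is a free, air-sensitive prenylphloroglucinol that still needs two different deprotections.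
- Comparison: on structure the two plans are equal, as both fix C6 by design. On mechanism the alternative uses familiar enolate reactions on an unfamiliar precursor, while the chosen plan uses an untested cycloaddition on simple, stable precursors. On step economy, the linear assembly of the C2–C6 chain with two stereocentres and an ynol ether is expected to exceed the ten steps of the chosen plan.

**Alternative 2:** The cut removes C8–C8a, C5–C6, C7–C8 and C4a–C5, so ring A is assembled on a finished, stereodefined ring C. Irradiation of the diazo ketone A3 with the siloxyalkyne A4 would start a Danheiser benzannulation: Wolff rearrangement, [2+2] cycloaddition, 4π opening and 6π closure, ending in A5.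

- In favour: every ring A substituent is placed by the mechanism, with the prenyl group coming from the alkyne. Conditions are neutral and compatible with acetals and the prenyl alkene. The C5 and C7 oxygens emerge differentiated, which the chosen plan cannot offer. The pericyclic cascade is at least as predictable mechanistically as the proposed catalytic cycloaddition.
- Against: A3 needs a trans-2-aryl-3-silyloxy dihydropyran with an acyl group on the enol ether carbon, made enantioselectively and then diazotised, which is a synthesis of its own. A4 is moisture-sensitive, and its prenyl alkene could be intercepted by the ketene intermediates. Three kinds of protecting group remain at the end.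
- Comparison: both plans are convergent and both solve C6. The alternative needs no enantioselective ring-forming step. The chosen plan is clearly shorter, because each of its fragments is two to five steps from commercial materials.

**Alternative 3:** Only C4–C4a is cut; O1–C2 already exists in the epoxy aryl ether A6. Under In(OTf)3 or in hexafluoroisopropanol the ortho carbon of ring A would attack the terminal epoxide carbon in a Friedel–Crafts alkylation, closing ring C and freeing the C3 hydroxyl in A7.

- In favour: ring A would come from the same symmetric phenol 6, so the plans are equal on the C6 question. C3 is not touched in the ring closure. Both stereocentres would come from a Sharpless epoxidation on the ring B fragment before ring A is attached. The reaction class, aryl glycidyl ether to chroman-3-ol, has closer precedent than the chosen key step, so on security of stereochemistry and precedent the alternative is better.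
- Against: the hindered benzylic aryl ether in A6 must be formed with clean inversion next to an epoxide. To keep C2 from ionising, ring B has to carry mesylates, whose later removal needs base or nucleophile strong enough to epimerise C2 of a catechin and to promote its oxidation. A Lewis acid meets acetals and the prenyl alkene. Attack at the internal epoxide carbon, giving a five-membered ring, competes.
- Comparison: the step count is similar or slightly higher, with two deprotection modes instead of one. The chosen plan is more convergent and uses one protecting group throughout.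

Key step: step 8

Assumption: which antipode of the phosphoric acid gives (2S,3S)-14 cannot be derived from first principles. It is assigned by a test reaction.

Remark: 11, 12 and 14 are drawn without the N→B dative bond, but boron is tetracoordinate in all three. In 14 and 15 boron occupies the place of the later hydroxyl; C2 reads S there only because boron ranks below carbon.

## Route

Step 1
Reactants: 1 5-chlororesorcinol
Product: 2 1-chloro-3,5-bis(methoxymethoxy)benzene
Conditions: MOMCl (2.6 equiv), i-Pr2NEt (3.5 equiv), CH2Cl2, 0 °C → rt
Reagents that add atoms: chloromethyl methyl ether, COCCl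
Why: Williamson-type O-alkylation of both phenols; the methoxymethyl ether is chosen because it directs the lithiation of step 2, survives organolithium, hot KOH, hydride and alkaline peroxide, and leaves under mild acid.

Step 2
Reactants: 2 1-chloro-3,5-bis(methoxymethoxy)benzene; 3 prenyl bromide
Product: 5 5-chloro-1,3-bis(methoxymethoxy)-2-(3-methylbut-2-en-1-yl)benzene, via aryllithium 4 (not isolated)
Conditions: n-BuLi (1.1 equiv), THF, −20 → 0 °C; then CuI (10 mol %), 3 (1.3 equiv), −78 °C → rt
Reagents that add atoms: none
Why: Directed ortho-metalation at the C–H between the two chelating acetal groups, para to chlorine; the C–Cl bond does not exchange with n-BuLi at this temperature, whereas a C–Br bond would. Copper-assisted SN2 alkylation takes the primary carbon of 3, because attack at the tertiary end would place a quaternary carbon between two ortho substituents.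

Step 3
Reactants: 5 5-chloro-1,3-bis(methoxymethoxy)-2-(3-methylbut-2-en-1-yl)benzene
Product: 6 3,5-bis(methoxymethoxy)-4-(3-methylbut-2-en-1-yl)phenol
Conditions: Pd2(dba)3 (2 mol %), t-BuXPhos (2-di-tert-butylphosphino-2′,4′,6′-triisopropylbiphenyl, 8 mol %), KOH (3 equiv), 1,4-dioxane/H2O 1:1, 100 °C; NaH2PO4 (aq) to pH 6
Reagents that add atoms: potassium hydroxide, [K+].[OH-]
Why: Palladium-catalysed C–O coupling of an aryl chloride with hydroxide (Buchwald–Hartwig-type hydroxylation); the bulky di-tert-butyl biarylphosphine promotes oxidative addition of the electron-rich chloride and C–O reductive elimination and disfavours arylation of the product phenoxide. Acetals and the isolated alkene are inert to aqueous KOH.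

Step 4
Reactants: 6 3,5-bis(methoxymethoxy)-4-(3-methylbut-2-en-1-yl)phenol
Product: 7 6-hydroxy-2,4-bis(methoxymethoxy)-3-(3-methylbut-2-en-1-yl)benzaldehyde
Conditions: MgCl2 (1.5 equiv), Et3N (3.8 equiv), (CH2O)n (6 equiv), MeCN, 80 °C
Reagents that add atoms: paraformaldehyde (as formaldehyde), C=O
Why: Magnesium-mediated ortho-formylation (Casnati–Skattebøl reaction): the magnesium phenoxide delivers formaldehyde to the ortho carbon through a chelate and a second formaldehyde oxidises the benzylic alkoxide. The two ortho positions of 6 are equivalent by symmetry, and the hydrogen-bonded aldehyde resists a second formylation.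

Step 5
Reactants: 7 6-hydroxy-2,4-bis(methoxymethoxy)-3-(3-methylbut-2-en-1-yl)benzaldehyde
Product: 8 2-(hydroxymethyl)-3,5-bis(methoxymethoxy)-4-(3-methylbut-2-en-1-yl)phenol
Conditions: NaBH4 (1.0 equiv), THF/MeOH 4:1, 0 °C; NH4Cl (aq); used crude at once
Reagents that add atoms: none
Why: Borohydride reduction of the aldehyde, leaving alkene and acetals untouched; 8 ionises easily at the benzylic carbon, so it is worked up neutral, not chromatographed, and carried straight into step 8.

Step 6
Reactants: 9 4-bromocatechol
Product: 10 4-bromo-1,2-bis(methoxymethoxy)benzene
Conditions: MOMCl (2.6 equiv), i-Pr2NEt (3.5 equiv), CH2Cl2, 0 °C → rt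
Reagents that add atoms: chloromethyl methyl ether, COCCl
Why: Williamson-type O-alkylation of both catechol hydroxyls; the para acetal oxygen later stabilises positive charge at C2 in the key step, and ring B carries the same protecting group as ring A.

Step 7
Reactants: 10 4-bromo-1,2-bis(methoxymethoxy)benzene; 11 vinylboronic acid MIDA ester
Product: 12 (E)-2-[3,4-bis(methoxymethoxy)phenyl]vinylboronic acid MIDA ester
Conditions: Pd(OAc)2 (5 mol %), P(o-tol)3 (10 mol %), Et3N (2 equiv), DMF (dry), 90 °C
Reagents that add atoms: none
Why: Heck reaction: the tetracoordinate boron of 11 cannot transmetalate under anhydrous conditions, so aryl–palladium inserts with aryl on the terminal carbon and syn β-hydride elimination gives the E alkene.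

Step 8
Reactants: 8 2-(hydroxymethyl)-3,5-bis(methoxymethoxy)-4-(3-methylbut-2-en-1-yl)phenol; 12 (E)-2-[3,4-bis(methoxymethoxy)phenyl]vinylboronic acid MIDA ester
Product: 14 (2S,3S)-2-[3,4-bis(methoxymethoxy)phenyl]-5,7-bis(methoxymethoxy)-6-(3-methylbut-2-en-1-yl)chroman-3-ylboronic acid MIDA ester (2,3-trans), via ortho-quinone methide 13 (not isolated)
Conditions: 3,3′-bis(2,4,6-triisopropylphenyl)-1,1′-binaphthyl-2,2′-diyl hydrogen phosphate (TRIP, 10 mol %, antipode chosen to give (2S,3S)-14), 12 (2.5 equiv), 5 Å MS, CH2Cl2, 0 °C → rt; 8 added over 6 h
Reagents that add atoms: none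
Why: Proposed new method: the acid protonates the benzylic hydroxyl of 8, water leaves with help from the three ring oxygens ortho and para to C4a, and the ortho-quinone methide 13 stays hydrogen-bonded to the chiral phosphate through O1. The boron-bearing alkene carbon of 12 attacks the exocyclic methylene (C3–C4) while positive charge grows at the benzylic carbon, stabilised by the para acetal oxygen of ring B and by hyperconjugation from the tetracoordinate C–B bond, and O1 then closes on that carbon (O1–C2), an asynchronous inverse-electron-demand oxa-[4+2] cycloaddition. The closest known reaction type is the chiral-phosphoric-acid-catalysed cycloaddition of ortho-quinone methides with electron-rich styrenes to 2-arylchromans; new here are the alkenyl MIDA boronate as the 2π partner and a quinone methide unsubstituted at the methide carbon. Ring C closes in the [4+2] mode, four atoms (O1, C8a, C4a, C4) from 13 and two (C2, C3) from 12. C3 is set in the C–C bond formation and C2 in the closure; their trans relation follows from suprafacial addition across the E alkene, and the absolute sense from the alkene face that the phosphate-bound 13 can reach in the catalyst pocket. Regioselectivity (aryl next to O1) is secured because the cation-stabilising aryl group and the β-boron effect act in the same direction. Chemoselectivity over the prenyl alkene and over Friedel–Crafts attack of C8 of a second molecule of 8 on 13 is secured by the excess of the more polarised alkene 12 and the low stationary concentration of 8.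

Step 9
Reactants: 14 (2S,3S)-2-[3,4-bis(methoxymethoxy)phenyl]-5,7-bis(methoxymethoxy)-6-(3-methylbut-2-en-1-yl)chroman-3-ylboronic acid MIDA ester
Product: 16 (2R,3S)-2-[3,4-bis(methoxymethoxy)phenyl]-5,7-bis(methoxymethoxy)-6-(3-methylbut-2-en-1-yl)chroman-3-ol, via boronic acid 15 (not isolated)
Conditions: 30% H2O2 (aq), 2 M NaOH (aq), THF, 0 °C → rt; Na2S2O3 (aq)
Reagents that add atoms: hydrogen peroxide, OO
Why: Hydroxide opens the MIDA cage to 15, and the hydroperoxide ate complex undergoes stereospecific 1,2-migration of C3 from boron to oxygen with retention, so the trans relation is kept. Peroxide is present from the start so that migration outruns β-elimination of the O1 aryloxide, and the electron-rich prenyl alkene is inert to alkaline peroxide.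

Step 10
Reactants: 16 (2R,3S)-2-[3,4-bis(methoxymethoxy)phenyl]-5,7-bis(methoxymethoxy)-6-(3-methylbut-2-en-1-yl)chroman-3-ol
Product: 17 6-prenylcatechin, (2R,3S)-2-(3,4-dihydroxyphenyl)-6-(3-methylbut-2-en-1-yl)chroman-3,5,7-triol
Conditions: HCl (1.25 M in MeOH), MeOH (degassed), argon, 0 → 35 °C
Reagents that add atoms: none
Why: Acid-catalysed acetal exchange moves the four methoxymethyl groups onto methanol; dilute acid at low temperature under argon stays below the conditions that protonate the prenyl alkene or ionise C2–O1, and no stereocentre is touched.

## Compound list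

1 | 5-chlororesorcinol (5-chlorobenzene-1,3-diol) | Oc1cc(O)cc(Cl)c1 | starting material
2 | 1-chloro-3,5-bis(methoxymethoxy)benzene | COCOc1cc(Cl)cc(OCOC)c1 | intermediate
3 | prenyl bromide (1-bromo-3-methylbut-2-ene) | CC(C)=CCBr | starting material
4 | [4-chloro-2,6-bis(methoxymethoxy)phenyl]lithium (not isolated) | [Li]c1c(OCOC)cc(Cl)cc1OCOC | intermediate
5 | 5-chloro-1,3-bis(methoxymethoxy)-2-(3-methylbut-2-en-1-yl)benzene | CC(C)=CCc1c(OCOC)cc(Cl)cc1OCOC | intermediate
6 | 3,5-bis(methoxymethoxy)-4-(3-methylbut-2-en-1-yl)phenol | CC(C)=CCc1c(OCOC)cc(O)cc1OCOC | intermediate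
7 | 6-hydroxy-2,4-bis(methoxymethoxy)-3-(3-methylbut-2-en-1-yl)benzaldehyde | CC(C)=CCc1c(OCOC)cc(O)c(C=O)c1OCOC | intermediate
8 | 2-(hydroxymethyl)-3,5-bis(methoxymethoxy)-4-(3-methylbut-2-en-1-yl)phenol | CC(C)=CCc1c(OCOC)cc(O)c(CO)c1OCOC | intermediate
9 | 4-bromocatechol (4-bromobenzene-1,2-diol) | Oc1ccc(Br)cc1O | starting material
10 | 4-bromo-1,2-bis(methoxymethoxy)benzene | COCOc1ccc(Br)cc1OCOC | intermediate
11 | vinylboronic acid MIDA ester (2-ethenyl-6-methyl-1,3,6,2-dioxazaborocane-4,8-dione) | C=CB1OC(=O)CN(C)CC(=O)O1 | starting material
12 | 2-{(E)-2-[3,4-bis(methoxymethoxy)phenyl]ethenyl}-6-methyl-1,3,6,2-dioxazaborocane-4,8-dione | CN1CC(=O)OB(/C=C/c2ccc(OCOC)c(OCOC)c2)OC(=O)C1 | intermediate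
13 | 3,5-bis(methoxymethoxy)-4-(3-methylbut-2-en-1-yl)-6-methylidenecyclohexa-2,4-dien-1-one (not isolated) | O=C1C=C(OCOC)C(CC=C(C)C)=C(OCOC)C1=C | intermediate
14 | 2-[(2S,3S)-2-[3,4-bis(methoxymethoxy)phenyl]-5,7-bis(methoxymethoxy)-6-(3-methylbut-2-en-1-yl)-3,4-dihydro-2H-chromen-3-yl]-6-methyl-1,3,6,2-dioxazaborocane-4,8-dione (2,3-trans) | CC(C)=CCc1c(OCOC)cc2c(c1OCOC)C[C@H](B1OC(=O)CN(C)CC(=O)O1)[C@@H](c1ccc(OCOC)c(OCOC)c1)O2 | intermediate
15 | [(2S,3S)-2-[3,4-bis(methoxymethoxy)phenyl]-5,7-bis(methoxymethoxy)-6-(3-methylbut-2-en-1-yl)-3,4-dihydro-2H-chromen-3-yl]boronic acid (not isolated) | CC(C)=CCc1c(OCOC)cc2c(c1OCOC)C[C@H](B(O)O)[C@@H](c1ccc(OCOC)c(OCOC)c1)O2 | intermediate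
16 | (2R,3S)-2-[3,4-bis(methoxymethoxy)phenyl]-5,7-bis(methoxymethoxy)-6-(3-methylbut-2-en-1-yl)-3,4-dihydro-2H-chromen-3-ol | CC(C)=CCc1c(OCOC)cc2c(c1OCOC)C[C@H](O)[C@@H](c1ccc(OCOC)c(OCOC)c1)O2 | intermediate
17 | 6-prenylcatechin, (2R,3S)-2-(3,4-dihydroxyphenyl)-6-(3-methylbut-2-en-1-yl)-3,4-dihydro-2H-chromene-3,5,7-triol | CC(C)=CCc1c(O)cc2c(c1O)C[C@H](O)[C@@H](c1ccc(O)c(O)c1)O2 | target

## Step count and least certain steps

Total: 10 steps. Longest linear sequence: 8 steps (steps 1–5, 8, 9, 10); the ring B branch is steps 6 and 7.

**Step 8 (key step).** Four things may go wrong: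

- oligomerisation, when the nucleophilic C8 of a second molecule of 8 adds to 13 faster than the alkene does;
- intramolecular acetal exchange between the C5 methoxymethyl ether and the benzylic hydroxyl;
- poor facial selectivity, because the alkene offers the catalyst no hydrogen-bonding handle;
- slow reaction, because 12 dissolves poorly in the non-polar medium that ion pairing needs.

The fallback uses known chemistry, sets out from 7 and 12 and returns at 16. Aqueous NaOH in THF hydrolyses 12 to (E)-2-[3,4-bis(methoxymethoxy)phenyl]vinylboronic acid F1. Condensation of 7 with F1 and catalytic dibenzylamine in toluene at 80–90 °C is a Petasis-type borono-Mannich reaction. Loss of the amine and oxa-6π electrocyclisation then give the racemic 2-aryl-2H-chromene F2. Copper-catalysed enantioselective protoboration of the styrene-like C3=C4 bond is run as a kinetic resolution (CuCl, a chiral bisphosphine such as (R,R)- or (S,S)-1,2-bis(2,5-diphenylphospholano)ethane, NaOt-Bu, B2pin2 0.55 equiv, MeOH, THF). It should convert the (2S) enantiomer, with boron entering at C3 anti to the C2 aryl group, into the trans (2S,3S) 3-pinacolboryl flavan F3. The isolated prenyl alkene is not a substrate for the copper boryl. NaBO3·4H2O in THF/H2O then gives 16. The price is the loss of the slower-reacting enantiomer of F2.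

**Step 2.** Alkylation at the tertiary end of 3, or coupling side reactions of the allylic bromide, may compete. A minor amount of lithiation next to chlorine would lose LiCl to an aryne. The fallback sets out from 2 and returns at 5. Aryllithium 4 is formed as before and quenched with allyl bromide, which has no regiochemical ambiguity, to give 2-allyl-5-chloro-1,3-bis(methoxymethoxy)benzene F4. Cross-metathesis with excess 2-methyl-2-butene (second-generation Grubbs catalyst, CH2Cl2, 40 °C) turns allyl into prenyl.

**Step 3.** Oxidative addition of the electron-rich chloride may be slow. The product phenoxide may be arylated by 5 to a diaryl ether, and the prenyl double bond may migrate at 100 °C. The fallback sets out from 5 and returns at 6. Miyaura borylation (Pd2(dba)3, 2-dicyclohexylphosphino-2′,4′,6′-triisopropylbiphenyl, B2pin2, KOAc, dioxane, 100 °C) gives the aryl pinacol boronate F5. NaBO3·4H2O in THF/H2O at rt gives 6. The phenoxide then never meets the palladium catalyst.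

**Step 7.** The electron-rich bromide may insert sluggishly. Traces of water may open the MIDA cage and divert the boronate into Suzuki-type coupling or protodeboronation. The fallback sets out from 10 and returns at 12. Suzuki–Miyaura vinylation with potassium vinyltrifluoroborate (PdCl2(dppf), Cs2CO3, THF/H2O, 80 °C) gives 4-ethenyl-1,2-bis(methoxymethoxy)benzene F6. Cross-metathesis with 11 (second-generation Grubbs catalyst, CH2Cl2, 40 °C) gives 12 with E geometry.

**Step 10.** Acid may protonate the prenyl alkene, with cyclisation onto the C5 or C7 hydroxyl. Cleavage of the two hindered ring A acetals may be incomplete, and the free polyphenol may oxidise in air during isolation. The fallback sets out from 16 and returns at 17. The acetals are cleaved without protic acid by ZnBr2 and 1-propanethiol in CH2Cl2 at 0 °C, which transfers the methoxymethyl group to sulfur. The crude pentaol is acetylated in the same flask (Ac2O, pyridine, DMAP) to the air-stable 6-prenylcatechin pentaacetate F7, which can be purified. Mild methanolysis (K2CO3, MeOH, 0 °C, argon, then dilute acetic acid) releases 17.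

## Further compounds

F1 | step 8 | (E)-2-[3,4-bis(methoxymethoxy)phenyl]vinylboronic acid | OB(O)/C=C/c1ccc(OCOC)c(OCOC)c1
F2 | step 8 | 2-[3,4-bis(methoxymethoxy)phenyl]-5,7-bis(methoxymethoxy)-6-(3-methylbut-2-en-1-yl)-2H-chromene (racemic) | CC(C)=CCc1c(OCOC)cc2c(c1OCOC)C=CC(c1ccc(OCOC)c(OCOC)c1)O2
F3 | step 8 | 2-[(2S,3S)-2-[3,4-bis(methoxymethoxy)phenyl]-5,7-bis(methoxymethoxy)-6-(3-methylbut-2-en-1-yl)-3,4-dihydro-2H-chromen-3-yl]-4,4,5,5-tetramethyl-1,3,2-dioxaborolane | CC(C)=CCc1c(OCOC)cc2c(c1OCOC)C[C@H](B1OC(C)(C)C(C)(C)O1)[C@@H](c1ccc(OCOC)c(OCOC)c1)O2
F4 | step 2 | 5-chloro-1,3-bis(methoxymethoxy)-2-(prop-2-en-1-yl)benzene | C=CCc1c(OCOC)cc(Cl)cc1OCOC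
F5 | step 3 | 2-[3,5-bis(methoxymethoxy)-4-(3-methylbut-2-en-1-yl)phenyl]-4,4,5,5-tetramethyl-1,3,2-dioxaborolane | CC(C)=CCc1c(OCOC)cc(B2OC(C)(C)C(C)(C)O2)cc1OCOC
F6 | step 7 | 4-ethenyl-1,2-bis(methoxymethoxy)benzene | C=Cc1ccc(OCOC)c(OCOC)c1
F7 | step 10 | (2R,3S)-2-(3,4-diacetoxyphenyl)-6-(3-methylbut-2-en-1-yl)-3,4-dihydro-2H-chromene-3,5,7-triyl triacetate | CC(C)=CCc1c(OC(C)=O)cc2c(c1OC(C)=O)C[C@H](OC(C)=O)[C@@H](c1ccc(OC(C)=O)c(OC(C)=O)c1)O2
A1 | alternative 1 | methyl 3-{[(1R,2S)-1-[3,4-bis(methoxymethoxy)phenyl]-2-(tert-butyldimethylsilyloxy)-9-methyl-5-oxodec-8-en-1-yl]oxy}prop-2-ynoate | COC(=O)C#CO[C@H](c1ccc(OCOC)c(OCOC)c1)[C@@H](O[Si](C)(C)C(C)(C)C)CCC(=O)CCC=C(C)C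
A2 | alternative 1 | (2R,3S)-2-[3,4-bis(methoxymethoxy)phenyl]-3-(tert-butyldimethylsilyloxy)-6-(3-methylbut-2-en-1-yl)-3,4-dihydro-2H-chromene-5,7-diol | CC(C)=CCc1c(O)cc2c(c1O)C[C@H](O[Si](C)(C)C(C)(C)C)[C@@H](c1ccc(OCOC)c(OCOC)c1)O2
A3 | alternative 2 | 1-[(2R,3S)-2-[3,4-bis(methoxymethoxy)phenyl]-3-(tert-butyldimethylsilyloxy)-3,4-dihydro-2H-pyran-6-yl]-2-diazoethan-1-one | O=C(C=[N+]=[N-])C1=CC[C@H](O[Si](C)(C)C(C)(C)C)[C@@H](c2ccc(OCOC)c(OCOC)c2)O1
A4 | alternative 2 | triisopropyl[(5-methylhex-4-en-1-yn-1-yl)oxy]silane | CC(C)=CCC#CO[Si](C(C)C)(C(C)C)C(C)C
A5 | alternative 2 | (2R,3S)-2-[3,4-bis(methoxymethoxy)phenyl]-3-(tert-butyldimethylsilyloxy)-6-(3-methylbut-2-en-1-yl)-7-(triisopropylsilyloxy)-3,4-dihydro-2H-chromen-5-ol | CC(C)=CCc1c(O[Si](C(C)C)(C(C)C)C(C)C)cc2c(c1O)C[C@H](O[Si](C)(C)C(C)(C)C)[C@@H](c1ccc(OCOC)c(OCOC)c1)O2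
A6 | alternative 3 | (S)-2-{(R)-[3,4-bis(methylsulfonyloxy)phenyl][3,5-bis(methoxymethoxy)-4-(3-methylbut-2-en-1-yl)phenoxy]methyl}oxirane | CC(C)=CCc1c(OCOC)cc(O[C@H](c2ccc(OS(C)(=O)=O)c(OS(C)(=O)=O)c2)[C@@H]2CO2)cc1OCOC
A7 | alternative 3 | 4-[(2R,3S)-3-hydroxy-5,7-bis(methoxymethoxy)-6-(3-methylbut-2-en-1-yl)-3,4-dihydro-2H-chromen-2-yl]-1,2-phenylene dimethanesulfonate | CC(C)=CCc1c(OCOC)cc2c(c1OCOC)C[C@H](O)[C@@H](c1ccc(OS(C)(=O)=O)c(OS(C)(=O)=O)c1)O2
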